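In eremophilane numbering the cis-8,9-diol of ring B marks a former C8=C9 alkene flanked by C7 and C10, so ring B is a Diels–Alder retron and C5–C10 and C6–C7 are cut together. One intramolecular [4+2] cycloaddition of an (E,E)-dienone (C7=C8–C9=C10, acetyl on C7 as masked isopropenyl) onto the C5=C6 isopropenyl group, tethered through C1–C4, should close rings A and B at once and set the quaternary C5 methyl, the trans C5/C10 fusion and the axial C7 substituent from the lone C4 stereocentre. The precursor is an acyclic trienone bearing a C2 dioxolane and one auxiliary-derived stereocentre.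

Key step: step 9

Remark: the decalins are numbered as eremophilanes (ring A = C1–C5, C10; ring B = C5–C10; C11 is the side-chain carbon on C7). β means the face carrying the C5 methyl and α the opposite face. Compounds 14, 16 and 23 are assumed to be purchasable.

Step 1
Reactants: 1 4-benzyloxazolidin-2-one (the enantiomer that gives the (S) acyl chain in step 2); 2 (E)-but-2-enoyl chloride
Product: 4 4-benzyl-3-[(E)-but-2-enoyl]oxazolidin-2-one, via lithium oxazolidinide 3 (not isolated)
Conditions: n-BuLi (1.0 equiv), THF, −78 °C; then 2, −78 → 0 °C; aq. NH4Cl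
Reagents that add atoms: none
Why: N-acylation of the lithiated carbamate by the acid chloride is the standard entry to N-enoyl imides, and the cold, amine-free conditions should keep the crotonyl double bond (E) and in conjugation.

Step 2
Reactants: 4 4-benzyl-3-[(E)-but-2-enoyl]oxazolidin-2-one; 5 isopropenylmagnesium bromide
Product: 6 4-benzyl-3-[(S)-3,4-dimethylpent-4-enoyl]oxazolidin-2-one
Conditions: 5 (1.5 equiv), CuBr·SMe2 (1.5 equiv), THF/Me2S, −78 → −20 °C; aq. NH4Cl; crystallisation or chromatography to remove the minor diastereomer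
Reagents that add atoms: none
Why: Copper-mediated conjugate addition to the metal-chelated s-cis N-enoyl imide should deliver the isopropenyl group to the β-carbon on the face away from the benzyl group, so the choice of auxiliary enantiomer sets the (S) centre that becomes C4.

Step 3
Reactants: 6 4-benzyl-3-[(S)-3,4-dimethylpent-4-enoyl]oxazolidin-2-one
Product: 7 (S)-3,4-dimethylpent-4-enoic acid
Conditions: LiOH, H2O2 (30%), THF/H2O 3:1, 0 °C; Na2SO3; 1 M HCl to pH 2 (product volatile, concentrated cold)
Reagents that add atoms: hydrogen peroxide, OO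
Why: Hydroperoxide-mediated cleavage of the N-acyl oxazolidinone attacks the exocyclic carbonyl selectively, so the acid is released with the β-stereocentre and the alkene untouched and the auxiliary is recovered.

Step 4
Reactants: 7 (S)-3,4-dimethylpent-4-enoic acid; 8 ethyl acetate
Product: 11 ethyl (S)-5,6-dimethyl-3-oxohept-6-enoate, via acyl imidazolide 9 (not isolated), via ethyl acetate lithium enolate 10 (not isolated)
Conditions: 7, CDI (1.1 equiv), THF, rt; separately 8 (2.3 equiv), LiN(i-Pr)2 (LDA, 2.2 equiv), THF, −78 °C; imidazolide added at −78 °C; 1 M HCl quench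
Reagents that add atoms: none
Why: Crossed Claisen condensation of the acyl imidazolide with the preformed ester enolate should give the β-keto ester (adding C1 and C10), because the second equivalent of enolate deprotonates the product and prevents over-addition.

Step 5
Reactants: 11 ethyl (S)-5,6-dimethyl-3-oxohept-6-enoate
Product: 12 ethyl 2-{2-[(S)-2,3-dimethylbut-3-enyl]-1,3-dioxolan-2-yl}acetate
Conditions: TMSOCH2CH2OTMS (1.5 equiv), TMSOTf (5 mol %), CH2Cl2, −78 → −20 °C; pyridine quench
Reagents that add atoms: 1,2-bis(trimethylsilyloxy)ethane, C[Si](C)(C)OCCO[Si](C)(C)C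
Why: Noyori ketalisation, driven by formation of hexamethyldisiloxane, should protect the C2 ketone under cold aprotic conditions that do not risk acid-catalysed migration of the isopropenyl double bond into the adjacent stereocentre.

Step 6
Reactants: 12 ethyl 2-{2-[(S)-2,3-dimethylbut-3-enyl]-1,3-dioxolan-2-yl}acetate
Product: 13 2-{2-[(S)-2,3-dimethylbut-3-enyl]-1,3-dioxolan-2-yl}acetaldehyde
Conditions: i-Bu2AlH (DIBAL-H, 1.1 equiv), CH2Cl2, −78 °C; MeOH, then aq. potassium sodium tartrate; used crude at once
Reagents that add atoms: none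
Why: Partial ester reduction should stop at the aldehyde because the aluminium hemiacetal, chelated by a dioxolane oxygen, is stable at −78 °C and collapses only on work-up.

Step 7
Reactants: 13 2-{2-[(S)-2,3-dimethylbut-3-enyl]-1,3-dioxolan-2-yl}acetaldehyde; 14 (triphenylphosphoranylidene)acetaldehyde
Product: 15 (E)-4-{2-[(S)-2,3-dimethylbut-3-enyl]-1,3-dioxolan-2-yl}but-2-enal
Conditions: 14 (1.1 equiv), toluene, 80 °C
Reagents that add atoms: none
Why: Wittig olefination with the stabilised formylmethylene ylide is (E)-selective and needs no base, and the conjugated enal formed is less electrophilic than the saturated aldehyde, so a second homologation should be slow.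

Step 8
Reactants: 15 (E)-4-{2-[(S)-2,3-dimethylbut-3-enyl]-1,3-dioxolan-2-yl}but-2-enal; 16 1-(triphenylphosphoranylidene)propan-2-one
Product: 17 (3E,5E)-7-{2-[(S)-2,3-dimethylbut-3-enyl]-1,3-dioxolan-2-yl}hepta-3,5-dien-2-one
Conditions: 16 (1.3 equiv), toluene, 90 °C
Reagents that add atoms: none
Why: A second Wittig reaction with the stabilised acetylmethylene ylide should add C7 and the acetyl group with (E) geometry and complete the (E,E)-dienone under neutral conditions.

Step 9
Reactants: 17 (3E,5E)-7-{2-[(S)-2,3-dimethylbut-3-enyl]-1,3-dioxolan-2-yl}hepta-3,5-dien-2-one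
Product: 18 (4S,5R,7S,10S)-12-noreremophil-8-ene-2,11-dione 2-(ethylene ketal), the trans-fused octalin with 4-methyl, 5-methyl and 7-acetyl on the β face and 10-H on the α face
Conditions: degassed toluene (0.01 M), BHT (10 mol %), silanised sealed tube, 200 °C, 24–72 h
Reagents that add atoms: none
Why: The step is a thermal, concerted, suprafacial [4+2] cycloaddition in which the C7=C8–C9=C10 dienone adds across the tethered C5=C6 alkene, forming C5–C10 and C6–C7 and leaving C8=C9; the closest known reaction type is the thermal intramolecular Diels–Alder reaction of 1,7,9-decatrienes with unactivated dienophiles, which gives octalins. Ring B closes as the cyclohexene of the cycloaddition (both new bonds lie in it), and ring A closes at the same moment as the six-membered ring built from the four-carbon tether C1–C4 with C5 and C10, through the C5–C10 bond alone. C7 is fixed relative to C10 by the (E,E) diene geometry, which puts the acetyl group cis to the C10–C1 bond; C5 and C10 are fixed relative to each other by the transition state with the tether exo and the C5 methyl endo, which gives the trans fusion; and the absolute sense of all three follows from C4, whose methyl takes the equatorial position of the chair-like tether and so selects one face of the dienophile. The step needs trans over cis fusion and one π-face: the first should be favoured by the chair-like tether and the gem-disubstituted C2 dioxolane, the second by the 1,3-diaxial clash that an axial C4 methyl would have with the axial dioxolane oxygen. The acetyl group gives no useful activation in this orientation, so high dilution, a radical inhibitor and acid-free glass are what should protect the dienone and the β,γ-unsaturated ketone product, and any cis-fused isomer would be removed by chromatography here.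

Step 10
Reactants: 18 (4S,5R,7S,10S)-12-noreremophil-8-ene-2,11-dione 2-(ethylene ketal)
Product: 19 (4S,5R,7S,8R,9S,10R)-8α,9α-dihydroxy-12-noreremophilane-2,11-dione 2-(ethylene ketal)
Conditions: OsO4 (5 mol %), NMO (1.5 equiv), acetone/H2O 8:1, rt; aq. Na2SO3
Reagents that add atoms: osmium tetroxide (catalytic oxygen carrier), O=[Os](=O)(=O)=O; N-methylmorpholine N-oxide, C[N+]1([O-])CCOCC1; water, O
Why: Upjohn syn-dihydroxylation should occur at the only alkene and from the α face, opposite the axial C5 methyl and the pseudoaxial C7 acetyl group, which sets C8 and C9 as the 8α,9α-cis-diol.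

Step 11
Reactants: 19 (4S,5R,7S,8R,9S,10R)-8α,9α-dihydroxy-12-noreremophilane-2,11-dione 2-(ethylene ketal)
Product: 20 the 8,9-O-isopropylidene acetal (acetonide) of 19
Conditions: 2-methoxypropene (3 equiv), PPTS (5 mol %), CH2Cl2, 0 °C; Et3N quench
Reagents that add atoms: 2-methoxypropene, C=C(C)OC
Why: Acid-catalysed acetal exchange is fast on a cis-1,2-diol at 0 °C and masks both hydroxyls, which removes the β-hydroxy ketone that could dehydrate and leaves no free OH for the titanium reagent of the next step.

Step 12
Reactants: 20 the 8,9-acetonide of 19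
Product: 21 (4S,5R,7R,8R,9S,10R)-8α,9α-(isopropylidenedioxy)eremophil-11-en-2-one ethylene ketal
Conditions: Cp2TiMe2 (3 equiv), toluene/THF, 65 °C, dark
Reagents that add atoms: bis(cyclopentadienyl)dimethyltitanium Cp2TiMe2, C[Ti](C)(C1C=CC=C1)C1C=CC=C1
Why: Petasis methylenation converts the methyl ketone into the isopropenyl group through an oxatitanacyclobutane under non-basic conditions, so C7 should not epimerise, the β-oxygen should not be eliminated and both acetals should survive.

Step 13
Reactants: 21 (4S,5R,7R,8R,9S,10R)-8α,9α-(isopropylidenedioxy)eremophil-11-en-2-one ethylene ketal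
Product: 22 (4S,5R,7R,8R,9S,10R)-8α,9α-dihydroxyeremophil-11-en-2-one
Conditions: 1 M HCl/THF 1:3, rt
Reagents that add atoms: water, O
Why: Acid-catalysed acetal hydrolysis should remove the acetonide and the dioxolane in one operation, the dilute acid at room temperature being too mild to hydrate or isomerise the isopropenyl group.

Step 14
Reactants: 23 (E)-3-methylpent-2-enoic acid
Product: 24 (E)-3-methylpent-2-enoyl chloride
Conditions: (COCl)2 (1.2 equiv), DMF (cat.), CH2Cl2, 0 °C → rt; volatiles removed, used crude
Reagents that add atoms: oxalyl chloride, O=C(Cl)C(Cl)=O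
Why: Chlorination through the catalytic chloroiminium species needs no amine base, so no vinylketene can form and the double bond should stay conjugated and (E).

Step 15
Reactants: 22 (4S,5R,7R,8R,9S,10R)-8α,9α-dihydroxyeremophil-11-en-2-one; 24 (E)-3-methylpent-2-enoyl chloride
Product: 26 (4S,5R,7R,8R,9S,10R)-8α-hydroxy-9α-[(E)-3-methylpent-2-enoyloxy]eremophil-11-en-2-one, via dibutylstannylene acetal 25 (not isolated)
Conditions: Bu2SnO (1.1 equiv), toluene, reflux (Dean–Stark); then 24 (1.05 equiv), toluene, 0 °C → rt
Reagents that add atoms: none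
Why: Regioselective acylation through the dibutylstannylene acetal should take place at the tin-activated equatorial C9 oxygen without added base and leave the axial C8 hydroxyl free, and the equatorial ester is also the expected thermodynamic site if the acyl group migrates.

Step 16
Reactants: 26 (4S,5R,7R,8R,9S,10R)-8α-hydroxy-9α-[(E)-3-methylpent-2-enoyloxy]eremophil-11-en-2-one
Product: 27 (2S,4S,5R,7R,8R,9S,10R)-2α,8α-dihydroxy-9α-[(E)-3-methylpent-2-enoyloxy]eremophil-11-ene, the target CNP0129603.2
Conditions: LiBH(s-Bu)3 (L-Selectride, 2.2 equiv), THF, −78 °C, 30 min; AcOH at −78 °C; pH 7 buffer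
Reagents that add atoms: none
Why: Reduction of the cyclohexanone by the bulky trialkylborohydride along the equatorial trajectory should give the axial 2α-alcohol (2S), while the β,β-disubstituted enoate is inert to hydride at −78 °C and the cold acidic quench leaves no alkoxide to shift the acyl group.

Compound list
1 | 4-benzyloxazolidin-2-one (one enantiomer; structures 1, 3, 4 and 6 do not show the hand of the auxiliary) | O=C1NC(Cc2ccccc2)CO1 | starting material
2 | (E)-but-2-enoyl chloride | C/C=C/C(=O)Cl | starting material
3 | lithium 4-benzyl-2-oxooxazolidin-3-ide | [Li+].O=C1[N-]C(Cc2ccccc2)CO1 | intermediate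
4 | 4-benzyl-3-[(E)-but-2-enoyl]oxazolidin-2-one | C/C=C/C(=O)N1C(Cc2ccccc2)COC1=O | intermediate
5 | isopropenylmagnesium bromide | CC(=C)[Mg]Br | starting material
6 | 4-benzyl-3-[(S)-3,4-dimethylpent-4-enoyl]oxazolidin-2-one | C=C(C)[C@@H](C)CC(=O)N1C(Cc2ccccc2)COC1=O | intermediate
7 | (S)-3,4-dimethylpent-4-enoic acid | C=C(C)[C@@H](C)CC(=O)O | intermediate
8 | ethyl acetate | CCOC(C)=O | starting material
9 | (S)-1-(imidazol-1-yl)-3,4-dimethylpent-4-en-1-one | C=C(C)[C@@H](C)CC(=O)n1ccnc1 | intermediate
10 | lithium 1-ethoxyethen-1-olate (lithium enolate of ethyl acetate) | [Li+].[O-]C(=C)OCC | intermediate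
11 | ethyl (S)-5,6-dimethyl-3-oxohept-6-enoate | C=C(C)[C@@H](C)CC(=O)CC(=O)OCC | intermediate
12 | ethyl 2-{2-[(S)-2,3-dimethylbut-3-enyl]-1,3-dioxolan-2-yl}acetate | C=C(C)[C@@H](C)CC1(CC(=O)OCC)OCCO1 | intermediate
13 | 2-{2-[(S)-2,3-dimethylbut-3-enyl]-1,3-dioxolan-2-yl}acetaldehyde | C=C(C)[C@@H](C)CC1(CC=O)OCCO1 | intermediate
14 | (triphenylphosphoranylidene)acetaldehyde | O=CC=P(c1ccccc1)(c1ccccc1)c1ccccc1 | starting material
15 | (E)-4-{2-[(S)-2,3-dimethylbut-3-enyl]-1,3-dioxolan-2-yl}but-2-enal | C=C(C)[C@@H](C)CC1(C/C=C/C=O)OCCO1 | intermediate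
16 | 1-(triphenylphosphoranylidene)propan-2-one | CC(=O)C=P(c1ccccc1)(c1ccccc1)c1ccccc1 | starting material
17 | (3E,5E)-7-{2-[(S)-2,3-dimethylbut-3-enyl]-1,3-dioxolan-2-yl}hepta-3,5-dien-2-one | C=C(C)[C@@H](C)CC1(C/C=C/C=C/C(C)=O)OCCO1 | intermediate
18 | (4S,5R,7S,10S)-12-noreremophil-8-ene-2,11-dione 2-(ethylene ketal) | CC(=O)[C@H]1C[C@]2(C)[C@@H](C)CC3(OCCO3)C[C@H]2C=C1 | intermediate
19 | (4S,5R,7S,8R,9S,10R)-8α,9α-dihydroxy-12-noreremophilane-2,11-dione 2-(ethylene ketal) | CC(=O)[C@H]1C[C@]2(C)[C@@H](C)CC3(OCCO3)C[C@H]2[C@H](O)[C@@H]1O | intermediate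
20 | 8,9-O-isopropylidene acetal of 19 | CC(=O)[C@H]1C[C@]2(C)[C@@H](C)CC3(OCCO3)C[C@H]2[C@@H]4OC(C)(C)O[C@H]14 | intermediate
21 | (4S,5R,7R,8R,9S,10R)-8α,9α-(isopropylidenedioxy)eremophil-11-en-2-one ethylene ketal | C=C(C)[C@H]1C[C@]2(C)[C@@H](C)CC3(OCCO3)C[C@H]2[C@@H]4OC(C)(C)O[C@H]14 | intermediate
22 | (4S,5R,7R,8R,9S,10R)-8α,9α-dihydroxyeremophil-11-en-2-one | C=C(C)[C@H]1C[C@]2(C)[C@@H](C)CC(=O)C[C@H]2[C@H](O)[C@@H]1O | intermediate
23 | (E)-3-methylpent-2-enoic acid | CC/C(C)=C/C(=O)O | starting material
24 | (E)-3-methylpent-2-enoyl chloride | CC/C(C)=C/C(=O)Cl | intermediate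
25 | 8,9-O-dibutylstannylene acetal of 22 | C=C(C)[C@H]1C[C@]2(C)[C@@H](C)CC(=O)C[C@H]2[C@@H]3O[Sn](CCCC)(CCCC)O[C@H]13 | intermediate
26 | (4S,5R,7R,8R,9S,10R)-8α-hydroxy-9α-[(E)-3-methylpent-2-enoyloxy]eremophil-11-en-2-one | C=C(C)[C@H]1C[C@]2(C)[C@@H](C)CC(=O)C[C@H]2[C@H](OC(=O)/C=C(\C)CC)[C@@H]1O | intermediate
27 | (2S,4S,5R,7R,8R,9S,10R)-2α,8α-dihydroxy-9α-[(E)-3-methylpent-2-enoyloxy]eremophil-11-ene (CNP0129603.2) | C=C(C)[C@H]1C[C@]2(C)[C@@H](C)C[C@H](O)C[C@H]2[C@H](OC(=O)/C=C(\C)CC)[C@@H]1O | target

Total step count: 16. Longest linear sequence: 15 steps (steps 1–13, 15 and 16); step 14 is a one-step side branch.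

Steps most likely to fail

Step 9. The cycloaddition of an unactivated, 1,1-disubstituted dienophile may be slower than thermal E/Z isomerisation of the dienone or opening of the dioxolane by β-elimination. The β,γ-unsaturated ketone product may also epimerise at C7 or move its double bond into conjugation at 200 °C, and the cis-fused transition state may compete. The fallback takes the carbonyl group out of the cycloaddition. Setting out from 17, Luche reduction (NaBH4, CeCl3·7H2O, MeOH, −40 °C) should give the (3E,5E)-dienol F1 as both carbinol epimers, and TBSCl/imidazole its silyl ether F2. The same thermal intramolecular Diels–Alder reaction then involves a plain alkyl-substituted diene and should give the trans-octalin silyl ether F3, which has no acidic C7 hydrogen. Bu4NF would free the octalin alcohol F4, and NaHCO3-buffered Dess–Martin oxidation would erase the extra carbinol centre and rejoin the route at 18.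

Step 15. Discrimination between the C8 and C9 hydroxyls may be poor in this hindered diol, double acylation may occur, or the acyl chloride may lose its double-bond position or geometry. The fallback fixes the regiochemistry with an orthoester. Setting out from 22, MeC(OMe)3 with catalytic PPTS should give the cyclic orthoacetate F5, whose opening in 80% aqueous AcOH is expected to place the acetyl group on the axial oxygen and give the 8α-acetate F6 with C9–OH free; any dimethyl ketal formed at C2 reverts in the same step. Acylation of the only free hydroxyl with 24 (pyridine, catalytic DMAP, CH2Cl2, 0 °C) would give the mixed diester F7. Selective methanolysis of the saturated acetate (K2CO3, MeOH, 0 °C), which should be much faster than that of the conjugated β,β-disubstituted ester, would rejoin the route at 26.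

Step 7. The weakly nucleophilic formyl ylide needs heat, during which the β-ketal aldehyde may open by β-elimination, and the enal formed may be homologated a second time to the dienal. The fallback builds the enal through the ester oxidation level. Setting out from 13, a Masamune–Roush Horner–Wadsworth–Emmons reaction (triethyl phosphonoacetate, LiCl, DBU, MeCN, 0 °C) should give the (E)-enoate F8. Reduction with i-Bu2AlH (2.2 equiv, CH2Cl2, −78 °C) would give the allylic alcohol F9, and MnO2 in CH2Cl2 would rejoin the route at 15.

Further compounds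
F1 | step 9 | (3E,5E)-7-{2-[(S)-2,3-dimethylbut-3-enyl]-1,3-dioxolan-2-yl}hepta-3,5-dien-2-ol (both carbinol epimers) | C=C(C)[C@@H](C)CC1(C/C=C/C=C/C(C)O)OCCO1
F2 | step 9 | tert-butyldimethylsilyl ether of F1 | C=C(C)[C@@H](C)CC1(C/C=C/C=C/C(C)O[Si](C)(C)C(C)(C)C)OCCO1
F3 | step 9 | 11-(tert-butyldimethylsilyloxy)-12-noreremophil-8-en-2-one ethylene ketal (ring configuration as in 18) | CC(O[Si](C)(C)C(C)(C)C)[C@H]1C[C@]2(C)[C@@H](C)CC3(OCCO3)C[C@H]2C=C1
F4 | step 9 | 11-hydroxy-12-noreremophil-8-en-2-one ethylene ketal | CC(O)[C@H]1C[C@]2(C)[C@@H](C)CC3(OCCO3)C[C@H]2C=C1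
F5 | step 15 | 8α,9α-(1-methoxyethylidenedioxy)eremophil-11-en-2-one (cyclic orthoacetate of 22) | C=C(C)[C@H]1C[C@]2(C)[C@@H](C)CC(=O)C[C@H]2[C@@H]3OC(C)(OC)O[C@H]13
F6 | step 15 | 8α-acetoxy-9α-hydroxyeremophil-11-en-2-one | C=C(C)[C@H]1C[C@]2(C)[C@@H](C)CC(=O)C[C@H]2[C@H](O)[C@@H]1OC(C)=O
F7 | step 15 | 8α-acetoxy-9α-[(E)-3-methylpent-2-enoyloxy]eremophil-11-en-2-one | C=C(C)[C@H]1C[C@]2(C)[C@@H](C)CC(=O)C[C@H]2[C@H](OC(=O)/C=C(\C)CC)[C@@H]1OC(C)=O
F8 | step 7 | ethyl (E)-4-{2-[(S)-2,3-dimethylbut-3-enyl]-1,3-dioxolan-2-yl}but-2-enoate | C=C(C)[C@@H](C)CC1(C/C=C/C(=O)OCC)OCCO1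
F9 | step 7 | (E)-4-{2-[(S)-2,3-dimethylbut-3-enyl]-1,3-dioxolan-2-yl}but-2-en-1-ol | C=C(C)[C@@H](C)CC1(C/C=C/CO)OCCO1
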